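## The problem

Target 23 is a 2,2-dimethyl-2H-chromene whose benzene ring (ring A) carries no hydrogen. The pyran (ring B) is fused across C4a–C8a, C5 bears a hydroxyl, C6 a 4-hydroxyphenylacetyl group, C7 a methoxy group and C8 a 3-methylbut-2-enyl chain. The molecule has no stereocenter, so the whole difficulty is regiochemical: three phloroglucinol-type oxygens must end as ring ether, free phenol and methyl ether, and three different carbon substituents must go onto the carbons between them. The C3=C4 double bond of the chromene and the prenyl alkene both add acid, electrophiles and hydrogen, which rules out hydrogenolysis and strong acids late in the route. The CH2 between ketone and aryl ring is enolisable and easily oxidised, and the ketone is flanked by two ortho substituents, so it is better grown from a carbonyl carbon already on the ring than introduced by acylation. The feature that opens the route is the position of C4a: it lies between the oxygen-bearing carbons C5 and C8a and para to the C7 methoxy group. If ring B is opened at O1–C2 and C3–C4, C4 becomes the formyl carbon of aldehyde 5, which has a mirror plane through CHO and OMe, so either hydroxyl closes the same pyran. The same pattern helps twice more: the C5 hydroxyl of chromenol 9 has one free ortho carbon (C6), and once C6 is filled a prenyl group on O5 can only travel to the para carbon C8.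

## Retrosynthesis

**23 ⇒ 22 (O–allyl bond).** The distal phenol must be masked while its benzylic carbon serves as a carbanion. An allyl ether is preferred to an acetal or silyl ether: it goes selectively onto the phenolic oxygen of 17, survives formation of a Grignard reagent, and comes off under the neutral allyl-transfer conditions of step 12. An acetal would expose ring B and the C8 side chain to acid in the last step. The forward reaction only has to leave the two alkenes and the chelated phenol alone.

**22 ⇒ 21 ⇒ 16 + 20 (carbonyl carbon–CH2 bond).** Cutting instead between C6 and the carbonyl carbon would mean acylating a ring carbon flanked by OH and OMe under Lewis acid, which ring B would not tolerate, and would carry an enolisable ketone through the thermal step. The chosen cut gives aldehyde 16 and benzylic Grignard reagent 20 (from chloride 19), with carbinol 21 oxidised afterwards. The forward steps must achieve addition to a hindered, chelated salicylaldehyde and oxidation of a benzylic carbinol beside a free phenol.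

**16 ⇒ 13 ⇒ 11 + 12 (C8–CH2 bond of the prenyl group).** Direct C-alkylation of C8 would give O/C mixtures or need acid. C8 is para to O5, and in 11 both carbons ortho to O5 (C4a and C6) are substituted. A prenyl group placed on O5 (ether 13) can therefore come to rest only at C8, after two consecutive [3,3] shifts through dienones 14 and 15 that return the unrearranged prenyl skeleton. The precursor 11 is five carbons simpler, and the only building block is bromide 12. The chromene and the aldehyde must survive about 190 °C.

**11 ⇒ 9 (C6–CHO bond).** The formyl group is both the future ketone carbon and the blocking group that forces the para shift. It is introduced by the chelation-controlled ortho-formylation of step 5, which passes through hydroxymethyl compound 10. C6 is the only free carbon ortho to the C5 hydroxyl of 9; the equally electron-rich C8 is para and is not reached by an ortho-specific reaction.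

**9 ⇒ 5 + 6 (C3–C4 and O1–C2 bonds; key disconnection).** Ring B is opened completely. The neighbouring cut (C4–C4a and O1–C2, i.e. attaching a C5 unit to 5-methoxyresorcinol 1) would have to choose between two different nucleophilic ring carbons. Here the ring carbon is already bonded to C4 as the formyl group of symmetric aldehyde 5, and the remaining four carbons come from Grignard reagent 6. Addition gives triol 7, and loss of water gives ortho-quinone methide 8, which closes to 9. The precursor has no ring B and no regiochemical ambiguity. The forward step requires 1,2-addition to a doubly deprotonated aldehyde and a dehydration mild enough for the chromene.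

**5 ⇒ 4 ⇒ 2 ⇒ 1 (C–CHO bond of ring A).** Electrophilic formylation of 1 would favour the carbon between OH and OMe and give the unsymmetrical aldehyde. Converting 1 into bis-acetal 2 and lithiating it gives aryllithium 3 at the carbon between the two acetal oxygens, and formylation then gives 4. Acid hydrolysis releases 5.

**19 ⇒ 18 ⇒ 17.** Chloride 19 comes from alcohol 18 by chlorodehydroxylation, and 18 from 4-hydroxybenzyl alcohol 17 by selective O-allylation of the phenol.

## Roads not taken

**Alternative 1:** The cut goes through ring A itself (C8–C8a and C6–C7, with C4a–C8a remade). It leads back to 3-(triisopropylsilyloxy)cyclobut-2-en-1-one (A1) and 1-methoxy-5-methylhex-4-en-1-yne (A2).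

- Forward step: on heating, A1 opens to a vinylketene, which adds to the ynol ether A2; the new cyclobutenone opens again and closes by 6π electrocyclisation to 3-methoxy-2-(3-methylbut-2-enyl)-5-(triisopropylsilyloxy)phenol (A3).
- Merits: the three oxygens of A3 are differentiated at once (free OH for O1, OMe, silyl ether for the C5 hydroxyl). The C8 prenyl group is present from the start. The free hydroxyl has a single open ortho carbon, the future C4a, so the later pyran closure is regiochemically fixed.
- Weak points: neither A1 nor A2 is commercial. A2 is a labile skipped enynyl ether that needs several steps and may isomerise at the temperature of the benzannulation. After A3, ring B and the hindered C6 ketone still have to be added.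
- Comparison: this road is better exactly where the chosen plan is weakest, since no 190 °C sigmatropic relay is needed to reach C8. Against that the chosen plan sets two cheap commercial phenols, no construction of a benzene ring, and a step count that the preparation of A1 and A2 alone would nearly use up.

**Alternative 2:** Ring B is made last, by cutting C4–C4a and O1–C2 of a fully substituted precursor, 1-[2-methoxy-6-(methoxymethoxy)-3-(3-methylbut-2-enyl)-4-(2-methylbut-3-yn-2-yloxy)phenyl]-2-[4-(methoxymethoxy)phenyl]ethanone (A4).

- Forward step: heating A4 causes an aromatic propargyl Claisen shift to the only free ortho carbon, enolisation, a [1,5]-hydrogen shift and oxa-6π closure. The product is 1-[7-methoxy-5-(methoxymethoxy)-2,2-dimethyl-8-(3-methylbut-2-enyl)-2H-chromen-6-yl]-2-[4-(methoxymethoxy)phenyl]ethanone (A5).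
- Merits: this cascade is probably the most reliable way to make a dimethylchromene. Its regiochemistry is forced because C8 is blocked, and the acid-sensitive chromene is carried through very few steps.
- Weak points: the regiochemical problem is moved into A4 and not solved there. A4 needs three differently treated oxygens, a prenyl group and the ketone placed on an open benzene, and a tertiary propargylic ether on a flanked phenol is not easy to make. The enolisable ketone and the prenyl group must survive the heating. The two acetal groups of A5 still have to be removed with acid from a molecule that then contains both alkenes.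
- Comparison: as a single step the thermal cascade is more secure than a Grignard addition to a bis-phenoxide, and it would be the better choice if A4 were at hand. The chosen plan sets against it a key step that meets no regiochemical choice, because its substrate is symmetric, and an ending without acid.

**Alternative 3:** The biomimetic cut breaks only O1–C2 and places a prenyl group on C4a between two hydroxyls, in 1-[2,4-dihydroxy-6-methoxy-3-(3-methylbut-2-enyl)phenyl]-2-[4-(methoxymethoxy)phenyl]ethanone (A6).

- Forward step: a high-potential quinone oxidant removes hydride from the benzylic CH2 of the C-prenyl group of A6, and the resulting ortho-quinone methide closes to 1-(5-hydroxy-7-methoxy-2,2-dimethyl-2H-chromen-6-yl)-2-[4-(methoxymethoxy)phenyl]ethanone (A7).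
- Merits: the C-prenylation between two hydroxyls that A6 requires is the natural reaction of such a ring, the oxidative closure of A6 to A7 is of a type well known for ortho-prenylphenols, and no organometallic reagent is needed for ring B.
- Weak points: in A6 two hydroxyls flank the prenyl group, so closure onto the chelated oxygen would give the angular regioisomer. The oxidant can also attack the activated CH2 of the deoxybenzoin unit that A6 already carries. A7 still lacks the C8 prenyl group, which cannot be present in A6 because the same oxidant would dehydrogenate it. It would have to be added to A7 by the same O-prenylation and para shift as in the chosen route, now beside an enolisable ketone.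
- Comparison: starting from A6 the step count would be similar and the chemistry of ring B gentler than a Grignard reaction. The chosen plan has to accept a more demanding organometallic step, but it faces no choice of hydroxyl in the ring closure and forms the ketone only after the thermal step.

Key step: step 4

Assumption: reagent 6 is bought as its THF solution; since the target has no stereocenter, the carbinols and dienones formed on the way (7, 14, 15, 21) are racemic.

## Route

Step 1
Reactants: 1 5-methoxybenzene-1,3-diol (5-methoxyresorcinol)
Product: 2 1-methoxy-3,5-bis(methoxymethoxy)benzene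
Conditions: MOMCl (2.6 equiv), iPr2NEt (3 equiv), CH2Cl2, 0 °C → rt
Reagents that add atoms: chloromethyl methyl ether, COCCl
Why: O-alkylation of both phenols with an α-chloro ether under amine base is routine for resorcinols; the methoxymethyl groups are chosen because they are the strongest ortho-directing groups available for step 2.

Step 2
Reactants: 2 1-methoxy-3,5-bis(methoxymethoxy)benzene
Product: 4 4-methoxy-2,6-bis(methoxymethoxy)benzaldehyde, via aryllithium 3 (not isolated)
Conditions: n-BuLi (1.2 equiv), TMEDA, THF, 0 °C; DMF, 0 °C → rt; aq NH4Cl
Reagents that add atoms: N,N-dimethylformamide, CN(C)C=O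
Why: Directed ortho-metalation: the carbon between the two acetal oxygens is complexed from both sides and should be lithiated in preference to the carbons between acetal and methoxy; formylation of 3 with DMF then gives the symmetric aldehyde. The symmetry of 4 makes the site of attack easy to verify.

Step 3
Reactants: 4 4-methoxy-2,6-bis(methoxymethoxy)benzaldehyde
Product: 5 2,6-dihydroxy-4-methoxybenzaldehyde
Conditions: 3 M aq HCl, MeOH, 50 °C
Reagents that add atoms: none
Why: Acid-catalysed acetal cleavage; both groups are ortho to the carbonyl and cleave readily, and the product is a stable vinylogous acid of the 2,4,6-trihydroxybenzaldehyde type.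

Step 4
Reactants: 5 2,6-dihydroxy-4-methoxybenzaldehyde; 6 2-methylprop-1-enylmagnesium bromide
Product: 9 7-methoxy-2,2-dimethyl-2H-chromen-5-ol, via benzylic triol 7 (not isolated), via ortho-quinone methide 8 (not isolated)
Conditions: 6 (4 equiv, 0.5 M in THF), THF, 0 °C → rt; sat. aq NH4Cl; then PPTS (10 mol %), 4 Å MS, toluene (dilute), 50 °C
Reagents that add atoms: none
Why: Two equivalents of 6 deprotonate the phenols and a third adds to the magnesium-chelated aldehyde, forming the C3–C4 bond; work-up gives triol 7. The C4 hydroxyl of 7 is benzylic, allylic and flanked by two ortho hydroxyls and a para methoxy group, so a trace of pyridinium acid at 50 °C should be enough to expel water and give ortho-quinone methide 8. 8 is a 1-oxatriene and closes by thermal disrotatory oxa-6π electrocyclisation, which makes the O1–C2 bond and the six-membered pyran (ring B) and restores the aromaticity of ring A. The closest known reaction type is the addition of 2-methylpropenyl Grignard reagents to salicylaldehydes followed by dehydrative cyclisation to 2,2-dimethyl-2H-chromenes; the same quinone methide is the intermediate of phenol–enal chromenylations. No stereocenter is left in 9; the carbinol center of 7 is racemic and is destroyed on dehydration. The one selectivity the step needs is the choice of the hydroxyl that becomes O1, and the mirror plane of 5 through CHO and OMe makes the two choices identical; since a proton shift lets either oxygen of 8 act as the carbonyl, both geometries of the exocyclic double bond lead to closure. Weak acid, dilution and molecular sieves are used so that the electron-rich product neither adds acid at C3=C4 nor captures 8 intermolecularly.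

Step 5
Reactants: 9 7-methoxy-2,2-dimethyl-2H-chromen-5-ol
Product: 11 5-hydroxy-7-methoxy-2,2-dimethyl-2H-chromene-6-carbaldehyde, via hydroxymethyl phenol 10 (not isolated)
Conditions: MgCl2 (2 equiv), Et3N (4 equiv), (CH2O)n (6 equiv), MeCN, reflux; sat. aq NH4Cl
Reagents that add atoms: paraformaldehyde (as formaldehyde), C=O
Why: Magnesium-mediated ortho-formylation of a phenol: the magnesium phenoxide delivers formaldehyde to the ortho carbon to give 10, which is oxidised in the flask by hydride transfer to a second formaldehyde (Oppenauer type). C6 is the only free carbon ortho to the C5 hydroxyl, and the non-acidic medium spares the chromene.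

Step 6
Reactants: 11 5-hydroxy-7-methoxy-2,2-dimethyl-2H-chromene-6-carbaldehyde; 12 1-bromo-3-methylbut-2-ene
Product: 13 7-methoxy-2,2-dimethyl-5-(3-methylbut-2-enyloxy)-2H-chromene-6-carbaldehyde
Conditions: 12 (1.5 equiv), K2CO3 (2 equiv), DMF, rt → 40 °C
Reagents that add atoms: none
Why: Williamson O-alkylation of the potassium phenoxide with a primary allylic bromide in a dipolar aprotic solvent; the chelated, flanked phenol reacts more slowly than a simple one, but O-alkylation remains the favoured course.

Step 7
Reactants: 13 7-methoxy-2,2-dimethyl-5-(3-methylbut-2-enyloxy)-2H-chromene-6-carbaldehyde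
Product: 16 5-hydroxy-7-methoxy-2,2-dimethyl-8-(3-methylbut-2-enyl)-2H-chromene-6-carbaldehyde, via ortho-dienone 14 (not isolated), via para-dienone 15 (not isolated)
Conditions: PhNEt2, 190 °C, sealed tube, Ar
Reagents that add atoms: none
Why: para-Claisen–Cope rearrangement: an aromatic Claisen [3,3] shift places the inverted allyl unit on a blocked ortho carbon (drawn for C6 in 14; attack on the other blocked ortho carbon would converge on the same product), a Cope [3,3] shift moves it to C8 (15), and enolisation restores ring A. Both ortho positions of O5 are substituted, so the side chain can only end at the para carbon C8, and the two inversions return the normal 3-methylbut-2-enyl group. The stereocenters of 14 and 15 are racemic and vanish on enolisation.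

Step 8
Reactants: 17 4-(hydroxymethyl)phenol (4-hydroxybenzyl alcohol)
Product: 18 [4-(prop-2-enyloxy)phenyl]methanol
Conditions: allyl bromide (1.1 equiv), K2CO3, acetone, reflux
Reagents that add atoms: 3-bromoprop-1-ene (allyl bromide), C=CCBr
Why: Carbonate deprotonates only the phenol, so Williamson alkylation is selective for the phenolic oxygen over the benzylic alcohol; the allyl ether is stable to organomagnesium chemistry and removable without acid.

Step 9
Reactants: 18 [4-(prop-2-enyloxy)phenyl]methanol
Product: 19 1-(chloromethyl)-4-(prop-2-enyloxy)benzene
Conditions: SOCl2 (1.2 equiv), CH2Cl2, 0 °C → rt; used without storage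
Reagents that add atoms: thionyl chloride, O=S(Cl)Cl
Why: Chlorodehydroxylation of an electron-rich benzylic alcohol with thionyl chloride is fast at 0 °C, and the allyl aryl ether is inert to the hydrogen chloride formed.

Step 10
Reactants: 16 5-hydroxy-7-methoxy-2,2-dimethyl-8-(3-methylbut-2-enyl)-2H-chromene-6-carbaldehyde; 19 1-(chloromethyl)-4-(prop-2-enyloxy)benzene
Product: 21 6-{1-hydroxy-2-[4-(prop-2-enyloxy)phenyl]ethyl}-7-methoxy-2,2-dimethyl-8-(3-methylbut-2-enyl)-2H-chromen-5-ol (racemic), via benzylic Grignard reagent 20 (not isolated)
Conditions: 19 (3.5 equiv), Mg turnings (I2-activated), THF, 0 °C → rt, slow addition; then 16, THF, −40 → 0 °C; sat. aq NH4Cl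
Reagents that add atoms: none
Why: Formation of a 4-alkoxybenzyl Grignard reagent (dilution and slow addition limit Wurtz coupling) followed by 1,2-addition to a salicylaldehyde: one equivalent is spent on the phenol, and the magnesium phenoxide then holds the aldehyde in a chelate for attack. The new carbinol center forms as a racemate and is erased in step 11; the crude product is kept away from acid.

Step 11
Reactants: 21 6-{1-hydroxy-2-[4-(prop-2-enyloxy)phenyl]ethyl}-7-methoxy-2,2-dimethyl-8-(3-methylbut-2-enyl)-2H-chromen-5-ol
Product: 22 1-[5-hydroxy-7-methoxy-2,2-dimethyl-8-(3-methylbut-2-enyl)-2H-chromen-6-yl]-2-[4-(prop-2-enyloxy)phenyl]ethanone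
Conditions: activated MnO2 (20 equiv), CH2Cl2, rt
Reagents that add atoms: none
Why: MnO2 oxidises benzylic alcohols selectively and is the standard reagent for ortho-hydroxybenzylic alcohols; it should leave the alkenes, the allyl ether and the fully substituted phenol alone. The product is stabilised by the hydrogen bond from the C5 hydroxyl to the new ketone.

Step 12
Reactants: 22 1-[5-hydroxy-7-methoxy-2,2-dimethyl-8-(3-methylbut-2-enyl)-2H-chromen-6-yl]-2-[4-(prop-2-enyloxy)phenyl]ethanone
Product: 23 1-[5-hydroxy-7-methoxy-2,2-dimethyl-8-(3-methylbut-2-enyl)-2H-chromen-6-yl]-2-(4-hydroxyphenyl)ethanone (CNP0287261.0)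
Conditions: Pd(PPh3)4 (5 mol %), morpholine (10 equiv), THF, rt
Reagents that add atoms: none
Why: Tsuji–Trost deallylation: zerovalent palladium ionises the aryl allyl ether to a π-allyl complex, which morpholine captures. At room temperature and neutral pH the C-prenyl group (no leaving group) and the tertiary cyclic allylic ether of ring B should not be ionised, and no acid touches the two alkenes.

## Compound list

1 | 5-methoxybenzene-1,3-diol (5-methoxyresorcinol) | COc1cc(O)cc(O)c1 | starting material
2 | 1-methoxy-3,5-bis(methoxymethoxy)benzene | COCOc1cc(OC)cc(OCOC)c1 | intermediate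
3 | [4-methoxy-2,6-bis(methoxymethoxy)phenyl]lithium | [Li]c1c(OCOC)cc(OC)cc1OCOC | intermediate
4 | 4-methoxy-2,6-bis(methoxymethoxy)benzaldehyde | COCOc1cc(OC)cc(OCOC)c1C=O | intermediate
5 | 2,6-dihydroxy-4-methoxybenzaldehyde | COc1cc(O)c(C=O)c(O)c1 | intermediate
6 | 2-methylprop-1-enylmagnesium bromide | CC(C)=C[Mg]Br | starting material
7 | 2-(1-hydroxy-3-methylbut-2-enyl)-5-methoxybenzene-1,3-diol (racemic) | COc1cc(O)c(C(O)C=C(C)C)c(O)c1 | intermediate
8 | 5-hydroxy-3-methoxy-6-(3-methylbut-2-enylidene)cyclohexa-2,4-dien-1-one (exocyclic double-bond geometry not fixed) | COC1=CC(=O)C(=CC=C(C)C)C(O)=C1 | intermediate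
9 | 7-methoxy-2,2-dimethyl-2H-chromen-5-ol | COc1cc(O)c2c(c1)OC(C)(C)C=C2 | intermediate
10 | 6-(hydroxymethyl)-7-methoxy-2,2-dimethyl-2H-chromen-5-ol | COc1cc2c(c(O)c1CO)C=CC(C)(C)O2 | intermediate
11 | 5-hydroxy-7-methoxy-2,2-dimethyl-2H-chromene-6-carbaldehyde | COc1cc2c(c(O)c1C=O)C=CC(C)(C)O2 | intermediate
12 | 1-bromo-3-methylbut-2-ene | CC(C)=CCBr | starting material
13 | 7-methoxy-2,2-dimethyl-5-(3-methylbut-2-enyloxy)-2H-chromene-6-carbaldehyde | COc1cc2c(c(OCC=C(C)C)c1C=O)C=CC(C)(C)O2 | intermediate
14 | 7-methoxy-2,2-dimethyl-6-(2-methylbut-3-en-2-yl)-5-oxo-5,6-dihydro-2H-chromene-6-carbaldehyde (racemic) | COC1=CC2=C(C=CC(C)(C)O2)C(=O)C1(C=O)C(C)(C)C=C | intermediate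
15 | 7-methoxy-2,2-dimethyl-8-(3-methylbut-2-enyl)-5-oxo-5,8-dihydro-2H-chromene-6-carbaldehyde (racemic) | COC1=C(C=O)C(=O)C2=C(OC(C)(C)C=C2)C1CC=C(C)C | intermediate
16 | 5-hydroxy-7-methoxy-2,2-dimethyl-8-(3-methylbut-2-enyl)-2H-chromene-6-carbaldehyde | COc1c(CC=C(C)C)c2c(c(O)c1C=O)C=CC(C)(C)O2 | intermediate
17 | 4-(hydroxymethyl)phenol (4-hydroxybenzyl alcohol) | OCc1ccc(O)cc1 | starting material
18 | [4-(prop-2-enyloxy)phenyl]methanol | OCc1ccc(OCC=C)cc1 | intermediate
19 | 1-(chloromethyl)-4-(prop-2-enyloxy)benzene | ClCc1ccc(OCC=C)cc1 | intermediate
20 | [4-(prop-2-enyloxy)benzyl]magnesium chloride | Cl[Mg]Cc1ccc(OCC=C)cc1 | intermediate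
21 | 6-{1-hydroxy-2-[4-(prop-2-enyloxy)phenyl]ethyl}-7-methoxy-2,2-dimethyl-8-(3-methylbut-2-enyl)-2H-chromen-5-ol (racemic) | COc1c(CC=C(C)C)c2c(c(O)c1C(O)Cc1ccc(OCC=C)cc1)C=CC(C)(C)O2 | intermediate
22 | 1-[5-hydroxy-7-methoxy-2,2-dimethyl-8-(3-methylbut-2-enyl)-2H-chromen-6-yl]-2-[4-(prop-2-enyloxy)phenyl]ethanone | COc1c(CC=C(C)C)c2c(c(O)c1C(=O)Cc1ccc(OCC=C)cc1)C=CC(C)(C)O2 | intermediate
23 | 1-[5-hydroxy-7-methoxy-2,2-dimethyl-8-(3-methylbut-2-enyl)-2H-chromen-6-yl]-2-(4-hydroxyphenyl)ethanone | COc1c(CC=C(C)C)c2c(c(O)c1C(=O)Cc1ccc(O)cc1)C=CC(C)(C)O2 | target

## Step count and least certain steps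

Total: 12 steps. Longest linear sequence: 10 steps (steps 1–7 and 10–12, from 1 to 23); steps 8 and 9 are a two-step side branch that joins at step 10.

**Step 4 (key step).** The most likely failure is incomplete addition, because the bis(bromomagnesium) salt of 5 is a poorly soluble and doubly deactivated aldehyde. The second is oligomer formation during dehydration, when the electron-rich phenols present capture quinone methide 8 before it cyclises. The fallback keeps the same two bonds and the same symmetric substrate but changes how the quinone methide is produced. It sets out from 5, which Boc2O and DMAP convert into 2-formyl-5-methoxy-1,3-phenylene bis(tert-butyl carbonate) F1. This aldehyde is neutral and soluble, and slightly more than one equivalent of 6 should add to it at −78 °C. On warming, the alkoxide takes a carbonate group from the neighbouring oxygen, the freed phenoxide expels tert-butyl carbonate without any acid, and electrocyclisation gives tert-butyl (7-methoxy-2,2-dimethyl-2H-chromen-5-yl) carbonate F2. K2CO3 in methanol removes the remaining carbonate, and the route is rejoined at 9.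

**Step 5.** The likely failure is condensation to diarylmethanes, because the hydroxymethyl stage 10 can ionise and alkylate a second molecule of the electron-rich chromenol before it is oxidised. The fallback replaces the formaldehyde chemistry by directed metalation and sets out from 9. MOMCl and iPr2NEt give 7-methoxy-5-(methoxymethoxy)-2,2-dimethyl-2H-chromene F3. n-BuLi in THF at 0 °C should lithiate C6, between the acetal and the methoxy oxygen, in preference to C8, and DMF then gives 7-methoxy-5-(methoxymethoxy)-2,2-dimethyl-2H-chromene-6-carbaldehyde F4. Dilute HCl in methanol at room temperature cleaves the acetal, which is ortho to the carbonyl and therefore labile, and the route is rejoined at 11.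

**Step 7.** The likely failures are loss of the prenyl group by ether cleavage at 190 °C and diversion of the crowded ortho-dienone, by deformylation or by arrest before the Cope shift, so that transfer to C8 is not clean. The fallback gives up the sigmatropic relay and sets out from 11. Iodination with NIS in DMF at 0 °C at the only free ring carbon, which is para to the phenol, should give 5-hydroxy-8-iodo-7-methoxy-2,2-dimethyl-2H-chromene-6-carbaldehyde F5. Stille coupling with tributyl(3-methylbut-2-enyl)stannane (Pd(PPh3)4, LiCl, DMF, 90 °C) joins the tin-bearing carbon to C8, and the route is rejoined at 16 with steps 6 and 7 bypassed.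

**Step 11.** The likely failure is slow oxidation of a carbinol flanked by two ortho substituents. During the long contact time, oxidation of the electron-rich phenol or loss of water from the carbinol towards a stilbene could compete. The fallback masks the phenol and sets out from 16. Allyl bromide and K2CO3 in DMF give 7-methoxy-2,2-dimethyl-8-(3-methylbut-2-enyl)-5-(prop-2-enyloxy)-2H-chromene-6-carbaldehyde F6. Reagent 20 (1.3 equiv) adds to give 1-[7-methoxy-2,2-dimethyl-8-(3-methylbut-2-enyl)-5-(prop-2-enyloxy)-2H-chromen-6-yl]-2-[4-(prop-2-enyloxy)phenyl]ethanol F7. Dess–Martin periodinane, now safe because no free phenol is present, gives 1-[7-methoxy-2,2-dimethyl-8-(3-methylbut-2-enyl)-5-(prop-2-enyloxy)-2H-chromen-6-yl]-2-[4-(prop-2-enyloxy)phenyl]ethanone F8. The conditions of step 12 then remove both allyl groups, and the route is rejoined at 23.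

## Further compounds

F1 | step 4 | 2-formyl-5-methoxy-1,3-phenylene bis(tert-butyl carbonate) | COc1cc(OC(=O)OC(C)(C)C)c(C=O)c(OC(=O)OC(C)(C)C)c1
F2 | step 4 | tert-butyl (7-methoxy-2,2-dimethyl-2H-chromen-5-yl) carbonate | COc1cc(OC(=O)OC(C)(C)C)c2c(c1)OC(C)(C)C=C2
F3 | step 5 | 7-methoxy-5-(methoxymethoxy)-2,2-dimethyl-2H-chromene | COCOc1cc(OC)cc2c1C=CC(C)(C)O2
F4 | step 5 | 7-methoxy-5-(methoxymethoxy)-2,2-dimethyl-2H-chromene-6-carbaldehyde | COCOc1c(C=O)c(OC)cc2c1C=CC(C)(C)O2
F5 | step 7 | 5-hydroxy-8-iodo-7-methoxy-2,2-dimethyl-2H-chromene-6-carbaldehyde | COc1c(I)c2c(c(O)c1C=O)C=CC(C)(C)O2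
F6 | step 11 | 7-methoxy-2,2-dimethyl-8-(3-methylbut-2-enyl)-5-(prop-2-enyloxy)-2H-chromene-6-carbaldehyde | COc1c(CC=C(C)C)c2c(c(OCC=C)c1C=O)C=CC(C)(C)O2
F7 | step 11 | 1-[7-methoxy-2,2-dimethyl-8-(3-methylbut-2-enyl)-5-(prop-2-enyloxy)-2H-chromen-6-yl]-2-[4-(prop-2-enyloxy)phenyl]ethanol (racemic) | COc1c(CC=C(C)C)c2c(c(OCC=C)c1C(O)Cc1ccc(OCC=C)cc1)C=CC(C)(C)O2
F8 | step 11 | 1-[7-methoxy-2,2-dimethyl-8-(3-methylbut-2-enyl)-5-(prop-2-enyloxy)-2H-chromen-6-yl]-2-[4-(prop-2-enyloxy)phenyl]ethanone | COc1c(CC=C(C)C)c2c(c(OCC=C)c1C(=O)Cc1ccc(OCC=C)cc1)C=CC(C)(C)O2
A1 | alternative 1 | 3-(triisopropylsilyloxy)cyclobut-2-en-1-one | O=C1CC(O[Si](C(C)C)(C(C)C)C(C)C)=C1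
A2 | alternative 1 | 1-methoxy-5-methylhex-4-en-1-yne | COC#CCC=C(C)C
A3 | alternative 1 | 3-methoxy-2-(3-methylbut-2-enyl)-5-(triisopropylsilyloxy)phenol | COc1cc(O[Si](C(C)C)(C(C)C)C(C)C)cc(O)c1CC=C(C)C
A4 | alternative 2 | 1-[2-methoxy-6-(methoxymethoxy)-3-(3-methylbut-2-enyl)-4-(2-methylbut-3-yn-2-yloxy)phenyl]-2-[4-(methoxymethoxy)phenyl]ethanone | COc1c(CC=C(C)C)c(OC(C)(C)C#C)cc(OCOC)c1C(=O)Cc1ccc(OCOC)cc1
A5 | alternative 2 | 1-[7-methoxy-5-(methoxymethoxy)-2,2-dimethyl-8-(3-methylbut-2-enyl)-2H-chromen-6-yl]-2-[4-(methoxymethoxy)phenyl]ethanone | COc1c(CC=C(C)C)c2c(c(OCOC)c1C(=O)Cc1ccc(OCOC)cc1)C=CC(C)(C)O2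
A6 | alternative 3 | 1-[2,4-dihydroxy-6-methoxy-3-(3-methylbut-2-enyl)phenyl]-2-[4-(methoxymethoxy)phenyl]ethanone | COc1cc(O)c(CC=C(C)C)c(O)c1C(=O)Cc1ccc(OCOC)cc1
A7 | alternative 3 | 1-(5-hydroxy-7-methoxy-2,2-dimethyl-2H-chromen-6-yl)-2-[4-(methoxymethoxy)phenyl]ethanone | COc1cc2c(c(O)c1C(=O)Cc1ccc(OCOC)cc1)C=CC(C)(C)O2
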